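(Its constants belong to no real substance; the run is a simulation.)

From 50 °C to 90 °C the step making second intermediate speeds up by a factor 30, so the question in these flasks is how much of it is on hand when open intermediate appears.

    partner B + target ⇌ idle adduct, settled at all times (K1 = 70 M⁻¹, ΔH1 = −19.0 kJ mol⁻¹)
    substrate + partner B → open intermediate (k2 = 46 M⁻¹ h⁻¹, Ea2 = 66.0 kJ mol⁻¹)
    open intermediate + second intermediate → target (k3 = 1300 M⁻¹ h⁻¹, Ea3 = 65.0 kJ mol⁻¹)
    2 open intermediate → homo product (k4 = 370 M⁻¹ h⁻¹, Ea4 = 47.0 kJ mol⁻¹)
    substrate + second intermediate → side product (k5 = 9.1 M⁻¹ h⁻¹, Ea5 = 63.0 kJ mol⁻¹)
    partner B + partner A → second intermediate (k6 = 4.7 M⁻¹ h⁻¹, Ea6 = 83.0 kJ mol⁻¹)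
    (constants at 70 °C)

the same everywhere: substrate 12 mM; partner A 30.0 mM; partner B 24.0 mM; time 8.0 h

|  | temperature | remark |
|---|---|---|
| east | 90 °C |  |
| south-east | 70 °C |  |
| west | 50 °C |  |
| south-west |  | at 50 °C until 4.0 h, from then on at 90 °C |

1. the best flask by share of target in all that became target or homo product or side product; "all alike" if 1.5 percentage points covers them all (east / south-east / west / south-west / all alike)
2. share of target in all that became target or homo product or side product, east
3. share of target in all that became target or homo product or side product, south-east
4. share of target in all that became target or homo product or side product, west
5. share of target in all that became target or homo product or side product, south-west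

- in percentages every species weighs as the substrate in it: one homo product counts as two
- for target the idle adduct is counted in
- where a step has two of a species, its rate is k times that concentration squared, and two are used at each turn
- at 70 °C the constants are as listed, elsewhere as the activation energies and enthalpies make them

Second intermediate and open intermediate are both made at a rate proportional to c(partner B), so partner B cancels from the ratio of the two rates. Taken at the charges, with each step's constant at the flask's temperature, that ratio is x: second intermediate made per open intermediate made. It is 0.255 at 70 °C, 0.177 at 50 °C and 0.355 at 90 °C, the supply ratio.

I solve both ends and join them, holding c(partner A) at its charge. Early, each second intermediate catches one open intermediate, and the surplus of open intermediate dimerises. The true ratio grows as c(substrate) falls, reaching one when the fraction of substrate left equals x, and after that every open intermediate finds a partner. Target is then x·ln(1/x) from the first stretch plus x from the second. This mark allows no dimerising after the join.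

If substrate finishes, the mark is 72.2% for east and 60.4% for south-east. South-west runs first on west's ratio and then on east's, and east's is larger, so I put east first.

West is the dispute: substrate may not finish there. One view holds partner B at its charge, twice the substrate. That leaves 12.1% of the substrate at the end, past the join, and gives a mark of 41.2%. The other view lets partner B fall towards 12.0 mM, what the substrate leaves of it, and takes the mean, 18.0 mM. That leaves 20.5%, short of the join, and the mark is 35.2%. I hold to the falling view.

The forecast names east, with 66% for east, 58% for south-east, 32% for west and 61% for south-west, on the grounds that “heat lets it keep pace with the open intermediate”, and its west figure is what one gets with partner B held at its starting value, while my own mark with partner B held stands at 41.2%.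

The simulation gives east as best, with 62.1% for east, 49.8% for south-east, 26.4% for west and 50.6% for south-west. West ends with 24.8% of its substrate, which sides with the falling view, and its partner B stands at 46.2%. South-west, still at 50 °C at 4.00 h, has 62.1% of its partner B left there. The readings lie under my marks by 10 percentage points in east, 11 points in south-east and 8.8 points in west.

Take east with 14 mM of partner B. The supply ratio stays 0.355, since partner B cancels, but serving the whole substrate charge would leave 2.00 mM of partner B, against 4.41 mM of second intermediate wanted before the join. This flask ends with partner B at 0.0275% and substrate at 24.4%, past the join. The mark for that stopping point is 63.2%. The flask reads 53.1%, which is 10 points under it, with 40.1% of the substrate as target and 33.1% as homo product.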